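**Retrosynthetic overview**

1. The strategy rests on one feature: the only stereocentre, C2 of ring C, is bonded to ether oxygen O1, and O1 sits on ring-A carbon C8a. Ring C is therefore closed at O1–C8a by intramolecular aryl C–O coupling of a C8a triflate with a preformed (S)-C2 hydroxyl, so the C2–O bond is never broken and C2 never passes through a chalcone.
2. C4=O comes from a C4 carbinol, silyl-protected during ring closure and of irrelevant configuration. The (S)-C2–OH comes from a ring-B aryl ketone by ruthenium-catalysed asymmetric transfer hydrogenation.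
3. C3–C4 comes from an aldol addition of the ring-B methyl ketone enolate to the ring-A 2-(triflyloxy)benzaldehyde.
4. The C3'–C6'' biaryl bond comes from Suzuki coupling of 6-iodo-5,7,4'-tri-O-benzylapigenin with a ring-B pinacol boronate.
5. Ring order: rings A and B and the three apigenin rings are purchased; ring C is the only ring built (step 12); the benzyl ethers fall in the last step.

Key step: step 12

**Remarks and assumptions**

- Abbreviations: ArA = 4-(benzyloxy)-2-methoxy-6-[(trifluoromethylsulfonyl)oxy]phenyl; ArB = 4-(benzyloxy)-3-{5,7-bis(benzyloxy)-2-[4-(benzyloxy)phenyl]-4-oxo-4H-chromen-6-yl}phenyl.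
- Assumption: 2,4-dihydroxy-6-methoxybenzaldehyde is taken as purchasable; otherwise it is the major Vilsmeier formylation product of 5-methoxyresorcinol.
- Remark: C4 is carried as a mixture of epimers (4RS) from step 9 to step 13 and converges to one ketone in step 14. Its oxygen is silylated so that the C2 hydroxyl is the only nucleophile in step 12 and no free alkoxide sits next to the triflate.
- Remark: the tri-ortho-oxygenated C3'–C6'' axis is taken to rotate freely on the laboratory time scale, as the target carries no axial descriptor.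

**Route**

Step 1
Reactants: 1 2,4-dihydroxy-6-methoxybenzaldehyde
Product: 2 4-(benzyloxy)-2-hydroxy-6-methoxybenzaldehyde
Conditions: BnBr (1.05 equiv), K2CO3, acetone, rt
Reagents that add atoms: benzyl bromide, BrCc1ccccc1
Why: Williamson ether synthesis; the 2-OH is held in a hydrogen bond to the formyl oxygen, so the freer and more acidic 4-OH should be alkylated selectively by one equivalent of bromide.

Step 2
Reactants: 2 4-(benzyloxy)-2-hydroxy-6-methoxybenzaldehyde
Product: 3 5-(benzyloxy)-2-formyl-3-methoxyphenyl trifluoromethanesulfonate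
Conditions: Tf2O, pyridine, CH2Cl2, 0 °C
Reagents that add atoms: trifluoromethanesulfonic anhydride, O=S(=O)(OS(=O)(=O)C(F)(F)F)C(F)(F)F
Why: O-sulfonylation of the remaining phenol gives the aryl triflate that later serves as the C8a electrophile; aldehyde and ethers are inert to Tf2O/pyridine at 0 °C.

Step 3
Reactants: 4 apigenin
Product: 5 7-(benzyloxy)-2-[4-(benzyloxy)phenyl]-5-hydroxy-4H-chromen-4-one
Conditions: BnBr (2.2 equiv), K2CO3, DMF, rt
Reagents that add atoms: benzyl bromide, BrCc1ccccc1
Why: Williamson ether synthesis; the 5-OH chelated to the C4 carbonyl is the least nucleophilic hydroxyl, so O7 and O4' should be benzylated and O5 left free to direct the next step.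

Step 4
Reactants: 5 7-(benzyloxy)-2-[4-(benzyloxy)phenyl]-5-hydroxy-4H-chromen-4-one
Product: 6 7-(benzyloxy)-2-[4-(benzyloxy)phenyl]-5-hydroxy-6-iodo-4H-chromen-4-one
Conditions: BnMe3N+ ICl2−, CaCO3, CH2Cl2/MeOH, rt
Reagents that add atoms: benzyltrimethylammonium dichloroiodate, C[N+](C)(C)Cc1ccccc1.Cl[I-]Cl
Why: electrophilic aromatic iodination; with a free chelated 5-OH and a 7-alkoxy group the dichloroiodate reagent is known to iodinate 5,7-dioxygenated flavones at C6 (ortho to the free phenol) and not at C8, while CaCO3 removes the HCl formed.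

Step 5
Reactants: 6 7-(benzyloxy)-2-[4-(benzyloxy)phenyl]-5-hydroxy-6-iodo-4H-chromen-4-one
Product: 7 5,7-bis(benzyloxy)-2-[4-(benzyloxy)phenyl]-6-iodo-4H-chromen-4-one
Conditions: BnBr, K2CO3, Bu4NI (cat.), DMF, 70 °C
Reagents that add atoms: benzyl bromide, BrCc1ccccc1
Why: Williamson ether synthesis under forcing conditions caps the hindered, chelated 5-OH so that no acidic phenol remains for the enolate and cross-coupling steps.

Step 6
Reactants: 8 3'-bromo-4'-hydroxyacetophenone
Product: 9 1-[4-(benzyloxy)-3-bromophenyl]ethanone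
Conditions: BnBr, K2CO3, acetone, reflux
Reagents that add atoms: benzyl bromide, BrCc1ccccc1
Why: Williamson ether synthesis of a simple phenol; the methyl ketone is not alkylated by carbonate.

Step 7
Reactants: 9 1-[4-(benzyloxy)-3-bromophenyl]ethanone
Product: 10 1-[4-(benzyloxy)-3-(4,4,5,5-tetramethyl-1,3,2-dioxaborolan-2-yl)phenyl]ethanone
Conditions: B2pin2, PdCl2(dppf) (3 mol%), KOAc, 1,4-dioxane, 90 °C
Reagents that add atoms: bis(pinacolato)diboron, CC1(C)OB(OC1(C)C)B1OC(C)(C)C(C)(C)O1
Why: Miyaura borylation of a mono-ortho-substituted aryl bromide; the weak base KOAc leaves the ketone untouched and suppresses homocoupling.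

Step 8
Reactants: 7 5,7-bis(benzyloxy)-2-[4-(benzyloxy)phenyl]-6-iodo-4H-chromen-4-one; 10 1-[4-(benzyloxy)-3-(4,4,5,5-tetramethyl-1,3,2-dioxaborolan-2-yl)phenyl]ethanone
Product: 11 6-[5-acetyl-2-(benzyloxy)phenyl]-5,7-bis(benzyloxy)-2-[4-(benzyloxy)phenyl]-4H-chromen-4-one (ArB–C(=O)CH3)
Conditions: Pd(OAc)2 (5 mol%), SPhos (10 mol%), K3PO4, toluene/H2O, 100 °C
Reagents that add atoms: none
Why: Suzuki–Miyaura cross-coupling forms the C3'–C6'' bond; the dialkylbiarylphosphine SPhos is the ligand of choice for tri-ortho-substituted biaryls, and aqueous phosphate is too weak to enolise the ketone for alpha-arylation.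

Step 9
Reactants: 11 6-[5-acetyl-2-(benzyloxy)phenyl]-5,7-bis(benzyloxy)-2-[4-(benzyloxy)phenyl]-4H-chromen-4-one; 3 5-(benzyloxy)-2-formyl-3-methoxyphenyl trifluoromethanesulfonate
Product: 13 rac-3-ArA-3-hydroxy-1-ArB-propan-1-one (racemic at the carbinol that becomes C4), via lithium enolate of the acetyl group 12 (not isolated)
Conditions: LiHMDS (1.0 equiv), THF, −78 °C; then 3, −78 °C; AcOH quench at −78 °C
Reagents that add atoms: none
Why: directed crossed aldol addition of a preformed lithium enolate to a non-enolisable aldehyde forms C3–C4; the cold acidic quench should forestall retro-aldol cleavage, dehydration and attack of the alkoxide on the neighbouring sulfonate, and the new carbinol centre is left racemic because it is oxidised in step 14.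

Step 10
Reactants: 13 rac-3-ArA-3-hydroxy-1-ArB-propan-1-one
Product: 14 rac-3-ArA-3-(tert-butyldimethylsilyloxy)-1-ArB-propan-1-one
Conditions: TBSOTf, 2,6-lutidine, CH2Cl2, −78 to 0 °C
Reagents that add atoms: tert-butyldimethylsilyl trifluoromethanesulfonate, CC(C)(C)[Si](C)(C)OS(=O)(=O)C(F)(F)F
Why: silylation of a hindered secondary alcohol with the silyl triflate; it masks the future C4 oxygen so that the molecule can no longer undergo retro-aldol cleavage and, in step 12, offers a single free hydroxyl and no alkoxide ortho to the triflate.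

Step 11
Reactants: 14 rac-3-ArA-3-(tert-butyldimethylsilyloxy)-1-ArB-propan-1-one
Product: 15 (1S,3RS)-3-ArA-3-(tert-butyldimethylsilyloxy)-1-ArB-propan-1-ol (C1 = future C2, C3 = future C4)
Conditions: RuCl[(S,S)-TsDPEN](p-cymene) (3 mol%), HCO2H/Et3N (1:2), CH2Cl2, 30 °C
Reagents that add atoms: none
Why: Noyori–Ikariya asymmetric transfer hydrogenation; the (S,S)-TsDPEN ruthenium hydride delivers hydride and proton through a six-membered transition state with the aryl group under the cymene ligand, which for aryl–CH2R ketones should give the (S)-carbinol under catalyst control in both C4 epimers, while the flavone vinylogous ester, the aryl triflate, the benzyl ethers and (in the amine-rich medium) the silyl ether are left alone.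

Step 12
Reactants: 15 (1S,3RS)-3-ArA-3-(tert-butyldimethylsilyloxy)-1-ArB-propan-1-ol
Product: 16 (2S,4RS)-7-(benzyloxy)-4-(tert-butyldimethylsilyloxy)-5-methoxy-2-ArB-chromane
Conditions: Pd(OAc)2 (5 mol%), RockPhos (di-tert-butyl biarylphosphine, 10 mol%), Cs2CO3, toluene, 80 °C
Reagents that add atoms: none
Why: Zerovalent palladium, generated from Pd(OAc)2 and the phosphine, inserts into the C8a–OTf bond; carbonate-assisted exchange of triflate for the C2 alkoxide on divalent palladium gives a seven-membered aryl palladium alkoxide, and C–O reductive elimination forms O1–C8a and regenerates the catalyst. The closest known reaction type is the palladium/di-tert-butylbiarylphosphine-catalysed intramolecular etherification of 3-(2-halophenyl)propanols, secondary carbinols included, to chromans, aryl triflates being established partners in palladium C–O coupling. Ring C closes as a six-membered ring by attack of the tethered oxygen on the ipso carbon C8a within the palladacycle (formally 6-exo), and no other ring size can form because the C4 oxygen is silylated. No stereocentre is created: only the O–H bond of the C2 carbinol is broken, so the (S) configuration from step 11 is carried over with retention, and C4 remains a spectator. The step needs reductive elimination to outrun beta-hydride elimination of the benzylic alkoxide, and oxidative addition to outrun base cleavage of the triflate; the bulky electron-rich phosphine secures the former, and the latter is helped by both ring-A alkoxy groups being meta to the triflate, by the absence of a free hydroxyl beside the sulfonate and by the mild, poorly soluble base Cs2CO3.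

Step 13
Reactants: 16 (2S,4RS)-7-(benzyloxy)-4-(tert-butyldimethylsilyloxy)-5-methoxy-2-ArB-chromane
Product: 17 (2S,4RS)-7-(benzyloxy)-5-methoxy-2-ArB-chroman-4-ol (penta-O-benzyl flavan-4-ol)
Conditions: Bu4NF, THF, 0 °C to rt
Reagents that add atoms: none
Why: fluoride-mediated cleavage of the silyl ether; the basic, non-acidic medium should keep the easily ionised 5,7-dioxygenated benzylic C4 carbinol intact, and C2 is not touched.

Step 14
Reactants: 17 (2S,4RS)-7-(benzyloxy)-5-methoxy-2-ArB-chroman-4-ol
Product: 18 (2S)-7-(benzyloxy)-5-methoxy-2-ArB-chroman-4-one (penta-O-benzyl flavanone)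
Conditions: Dess–Martin periodinane, NaHCO3, CH2Cl2, 0 °C to rt
Reagents that add atoms: none
Why: Dess–Martin oxidation of a secondary benzylic alcohol merges both C4 epimers into one ketone; the buffered, non-basic conditions should avoid both ionisation at C4 and the retro-oxa-Michael ring opening that would racemise C2.

Step 15
Reactants: 18 (2S)-7-(benzyloxy)-5-methoxy-2-ArB-chroman-4-one
Product: 19 (2S)-7-hydroxy-2-{4-hydroxy-3-[5,7-dihydroxy-2-(4-hydroxyphenyl)-4-oxo-4H-chromen-6-yl]phenyl}-5-methoxychroman-4-one (target, CNP0332590.1)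
Conditions: H2 (1 atm), Pd/C (10% palladium on carbon), EtOAc/MeOH, rt
Reagents that add atoms: none
Why: catalytic hydrogenolysis removes the five O-benzyl groups under neutral conditions that do not epimerise C2; at 1 atm and room temperature, with the reaction stopped on full debenzylation, the flavone C2''=C3'' bond, the C4 ketone, the C2–O1 bond and the methyl ether should survive.

**Compound list**

1 | 2,4-dihydroxy-6-methoxybenzaldehyde | COc1cc(O)cc(O)c1C=O | starting material
2 | 4-(benzyloxy)-2-hydroxy-6-methoxybenzaldehyde | COc1cc(OCc2ccccc2)cc(O)c1C=O | intermediate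
3 | 5-(benzyloxy)-2-formyl-3-methoxyphenyl trifluoromethanesulfonate | COc1cc(OCc2ccccc2)cc(OS(=O)(=O)C(F)(F)F)c1C=O | intermediate
4 | apigenin | O=c1cc(-c2ccc(O)cc2)oc2cc(O)cc(O)c12 | starting material
5 | 7-(benzyloxy)-2-[4-(benzyloxy)phenyl]-5-hydroxy-4H-chromen-4-one | O=c1cc(-c2ccc(OCc3ccccc3)cc2)oc2cc(OCc3ccccc3)cc(O)c12 | intermediate
6 | 7-(benzyloxy)-2-[4-(benzyloxy)phenyl]-5-hydroxy-6-iodo-4H-chromen-4-one | O=c1cc(-c2ccc(OCc3ccccc3)cc2)oc2cc(OCc3ccccc3)c(I)c(O)c12 | intermediate
7 | 5,7-bis(benzyloxy)-2-[4-(benzyloxy)phenyl]-6-iodo-4H-chromen-4-one | O=c1cc(-c2ccc(OCc3ccccc3)cc2)oc2cc(OCc3ccccc3)c(I)c(OCc3ccccc3)c12 | intermediate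
8 | 3'-bromo-4'-hydroxyacetophenone | CC(=O)c1ccc(O)c(Br)c1 | starting material
9 | 1-[4-(benzyloxy)-3-bromophenyl]ethanone | CC(=O)c1ccc(OCc2ccccc2)c(Br)c1 | intermediate
10 | 1-[4-(benzyloxy)-3-(4,4,5,5-tetramethyl-1,3,2-dioxaborolan-2-yl)phenyl]ethanone | CC(=O)c1ccc(OCc2ccccc2)c(B2OC(C)(C)C(C)(C)O2)c1 | intermediate
11 | 6-[5-acetyl-2-(benzyloxy)phenyl]-5,7-bis(benzyloxy)-2-[4-(benzyloxy)phenyl]-4H-chromen-4-one | CC(=O)c1ccc(OCc2ccccc2)c(-c2c(OCc3ccccc3)cc3oc(-c4ccc(OCc5ccccc5)cc4)cc(=O)c3c2OCc2ccccc2)c1 | intermediate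
12 | lithium enolate of 11 (not isolated) | [Li+].[O-]C(=C)c1ccc(OCc2ccccc2)c(-c2c(OCc3ccccc3)cc3oc(-c4ccc(OCc5ccccc5)cc4)cc(=O)c3c2OCc2ccccc2)c1 | intermediate
13 | rac-3-ArA-3-hydroxy-1-ArB-propan-1-one | COc1cc(OCc2ccccc2)cc(OS(=O)(=O)C(F)(F)F)c1C(O)CC(=O)c1ccc(OCc2ccccc2)c(-c2c(OCc3ccccc3)cc3oc(-c4ccc(OCc5ccccc5)cc4)cc(=O)c3c2OCc2ccccc2)c1 | intermediate
14 | rac-3-ArA-3-(tert-butyldimethylsilyloxy)-1-ArB-propan-1-one | COc1cc(OCc2ccccc2)cc(OS(=O)(=O)C(F)(F)F)c1C(O[Si](C)(C)C(C)(C)C)CC(=O)c1ccc(OCc2ccccc2)c(-c2c(OCc3ccccc3)cc3oc(-c4ccc(OCc5ccccc5)cc4)cc(=O)c3c2OCc2ccccc2)c1 | intermediate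
15 | (1S,3RS)-3-ArA-3-(tert-butyldimethylsilyloxy)-1-ArB-propan-1-ol (silyl ether carbon as epimer mixture) | COc1cc(OCc2ccccc2)cc(OS(=O)(=O)C(F)(F)F)c1C(O[Si](C)(C)C(C)(C)C)C[C@H](O)c1ccc(OCc2ccccc2)c(-c2c(OCc3ccccc3)cc3oc(-c4ccc(OCc5ccccc5)cc4)cc(=O)c3c2OCc2ccccc2)c1 | intermediate
16 | (2S,4RS)-7-(benzyloxy)-4-(tert-butyldimethylsilyloxy)-5-methoxy-2-ArB-chromane (C4 as epimer mixture) | COc1cc(OCc2ccccc2)cc2c1C(O[Si](C)(C)C(C)(C)C)C[C@@H](c1ccc(OCc3ccccc3)c(-c3c(OCc4ccccc4)cc4oc(-c5ccc(OCc6ccccc6)cc5)cc(=O)c4c3OCc3ccccc3)c1)O2 | intermediate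
17 | (2S,4RS)-7-(benzyloxy)-5-methoxy-2-ArB-chroman-4-ol (C4 as epimer mixture) | COc1cc(OCc2ccccc2)cc2c1C(O)C[C@@H](c1ccc(OCc3ccccc3)c(-c3c(OCc4ccccc4)cc4oc(-c5ccc(OCc6ccccc6)cc5)cc(=O)c4c3OCc3ccccc3)c1)O2 | intermediate
18 | (2S)-7-(benzyloxy)-5-methoxy-2-ArB-chroman-4-one | COc1cc(OCc2ccccc2)cc2c1C(=O)C[C@@H](c1ccc(OCc3ccccc3)c(-c3c(OCc4ccccc4)cc4oc(-c5ccc(OCc6ccccc6)cc5)cc(=O)c4c3OCc3ccccc3)c1)O2 | intermediate
19 | (2S)-7-hydroxy-2-{4-hydroxy-3-[5,7-dihydroxy-2-(4-hydroxyphenyl)-4-oxo-4H-chromen-6-yl]phenyl}-5-methoxychroman-4-one | COc1cc(O)cc2c1C(=O)C[C@@H](c1ccc(O)c(-c3c(O)cc4oc(-c5ccc(O)cc5)cc(=O)c4c3O)c1)O2 | target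

**Step count and risks**

Total step count: 15. Longest linear sequence: 11 steps (apigenin 4 to target 19 through steps 3, 4, 5, 8, 9, 10, 11, 12, 13, 14, 15).

Steps most likely to fail:

1. Step 12 (ring closure at O1–C8a). Three processes could intervene. The benzylic palladium alkoxide may undergo beta-hydride elimination, which would oxidise the C2 carbinol, reduce the arene and, if reversible, erode the configuration at C2. The base may cleave the triflate at sulfur before oxidative addition. The silyl group may migrate from the C4 oxygen to the C2 oxygen. The fallback closes ring C at O1–C2 instead, by Mitsunobu etherification with inversion. It sets out from ketone 14: transfer hydrogenation with the enantiomeric catalyst RuCl[(R,R)-TsDPEN](p-cymene) should give (1R,3RS)-3-ArA-3-(tert-butyldimethylsilyloxy)-1-ArB-propan-1-ol F1; hydrolysis of the aryl triflate (Et4NOH, 1,4-dioxane, rt) should give the phenol (1R,3RS)-3-[4-(benzyloxy)-2-hydroxy-6-methoxyphenyl]-3-(tert-butyldimethylsilyloxy)-1-ArB-propan-1-ol F2; PPh3/DIAD in THF at 0 °C should then displace the activated (R)-carbinol by the phenol oxygen with inversion, returning to the route at silyl ether 16.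

2. Step 9 (aldol union). The lithium aldolate may revert by retro-aldol cleavage on warming, lose hydroxide by E1cB elimination to the enone, or attack the neighbouring sulfonyl group. The fallback avoids any metal alkoxide. It sets out from ketone 11, which is converted (TMSOTf, Et3N, CH2Cl2, 0 °C) into the trimethylsilyl enol ether of 11 F3; a Mukaiyama aldol addition of this enol ether to aldehyde 3 (BF3·OEt2, CH2Cl2, −78 °C, aqueous work-up) should return to the route at aldol 13.

3. Step 8 (biaryl coupling). Transmetalation and reductive elimination at the doubly ortho-flanked C6'' may be slow, letting protodeboronation of 10 and reduction of the iodide take over. The fallback removes one bulky ortho group from the electrophile by coupling before the 5-O-benzylation. It sets out from iodophenol 6, which is coupled with boronate 10 under the same palladium/SPhos conditions to give 6-[5-acetyl-2-(benzyloxy)phenyl]-7-(benzyloxy)-2-[4-(benzyloxy)phenyl]-5-hydroxy-4H-chromen-4-one F4; benzylation of its 5-OH (BnBr, K2CO3, DMF, 70 °C) returns to the route at ketone 11.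

**Further compounds**

F1 | step 12 | (1R,3RS)-3-ArA-3-(tert-butyldimethylsilyloxy)-1-ArB-propan-1-ol | COc1cc(OCc2ccccc2)cc(OS(=O)(=O)C(F)(F)F)c1C(O[Si](C)(C)C(C)(C)C)C[C@@H](O)c1ccc(OCc2ccccc2)c(-c2c(OCc3ccccc3)cc3oc(-c4ccc(OCc5ccccc5)cc4)cc(=O)c3c2OCc2ccccc2)c1
F2 | step 12 | (1R,3RS)-3-[4-(benzyloxy)-2-hydroxy-6-methoxyphenyl]-3-(tert-butyldimethylsilyloxy)-1-ArB-propan-1-ol | COc1cc(OCc2ccccc2)cc(O)c1C(O[Si](C)(C)C(C)(C)C)C[C@@H](O)c1ccc(OCc2ccccc2)c(-c2c(OCc3ccccc3)cc3oc(-c4ccc(OCc5ccccc5)cc4)cc(=O)c3c2OCc2ccccc2)c1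
F3 | step 9 | trimethylsilyl enol ether of 11 | C=C(O[Si](C)(C)C)c1ccc(OCc2ccccc2)c(-c2c(OCc3ccccc3)cc3oc(-c4ccc(OCc5ccccc5)cc4)cc(=O)c3c2OCc2ccccc2)c1
F4 | step 8 | 6-[5-acetyl-2-(benzyloxy)phenyl]-7-(benzyloxy)-2-[4-(benzyloxy)phenyl]-5-hydroxy-4H-chromen-4-one | CC(=O)c1ccc(OCc2ccccc2)c(-c2c(OCc3ccccc3)cc3oc(-c4ccc(OCc5ccccc5)cc4)cc(=O)c3c2O)c1
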